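The synthesis rests on cutting the C6–O and C7–acyl bonds of the benzofuran in one stroke. On the benzo ring, the C6 hydroxyl and the C7 propanoyl group are neighbours (an ortho-hydroxyaryl ketone), and C7 sits beside C7a, which carries the ring oxygen O1. A C6–C7 aryne is therefore polarized by O1: a carboxylate adds through oxygen at C6 and the C7 anion captures the acyl group, so hydroxyl and ketone arrive together with the correct orientation. The precursor is the complete 2-aryl-3-aroylbenzofuran carrying triflate at C6 and trimethylsilyl at C7, assembled by two directed lithiations, Sonogashira coupling and carbonylative annulation. Global demethylation then gives the target.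

Key step: step 8

Remark: the target has no stereocenter and no stereogenic double bond, so no step has to set configuration; the locants O1, C2, C3, C3a, C4 to C7 and C7a refer to the benzofuran.

Step 1
Reactants: 1 5-methoxyresorcinol
Product: 2 1-methoxy-3,5-bis(methoxymethoxy)benzene
Conditions: NaH, MOMCl, DMF, 0 °C to rt
Reagents that add atoms: chloromethyl methyl ether, COCCl
Why: Double O-alkylation of the sodium phenoxides by the chloromethyl ether (Williamson-type acetal formation) should install two acetal groups that survive organolithium reagents and direct the metalations that follow.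

Step 2
Reactants: 2 1-methoxy-3,5-bis(methoxymethoxy)benzene
Product: 4 [4-methoxy-2,6-bis(methoxymethoxy)phenyl]trimethylsilane, via aryllithium 3 (not isolated)
Conditions: n-BuLi, THF, 0 °C to rt; then TMSCl, −78 °C to rt
Reagents that add atoms: chlorotrimethylsilane, C[Si](C)(C)Cl
Why: Directed ortho-metalation should occur at the one position flanked by two chelating acetal oxygens, and silylation of the aryllithium places silicon on the future C7 before any carbonyl group exists.

Step 3
Reactants: 4 [4-methoxy-2,6-bis(methoxymethoxy)phenyl]trimethylsilane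
Product: 6 [3-iodo-4-methoxy-2,6-bis(methoxymethoxy)phenyl]trimethylsilane, via aryllithium 5 (not isolated)
Conditions: n-BuLi, TMEDA, THF, −20 to 0 °C; then I2, −78 °C
Reagents that add atoms: iodine, II
Why: With the most acidic site blocked by silicon, a second directed ortho-metalation should take place between an acetal oxygen and the methoxy group (the two such sites are equivalent by symmetry), and iodine traps the aryllithium at a temperature at which the aryl–silicon bond is not attacked.

Step 4
Reactants: 6 [3-iodo-4-methoxy-2,6-bis(methoxymethoxy)phenyl]trimethylsilane; 7 4-ethynylanisole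
Product: 8 {4-methoxy-3-[(4-methoxyphenyl)ethynyl]-2,6-bis(methoxymethoxy)phenyl}trimethylsilane
Conditions: PdCl2(PPh3)2 (5 mol%), CuI (5 mol%), Et3N, DMF, 65 °C
Reagents that add atoms: none
Why: Sonogashira coupling of the aryl iodide with the terminal alkyne should form the aryl–alkyne bond, and both phenols stay masked here so that the product cannot close to a 3-unsubstituted benzofuran under copper and heat.

Step 5
Reactants: 8 {4-methoxy-3-[(4-methoxyphenyl)ethynyl]-2,6-bis(methoxymethoxy)phenyl}trimethylsilane
Product: 10 5-methoxy-4-[(4-methoxyphenyl)ethynyl]-2-(trimethylsilyl)benzene-1,3-diol, via bis(trimethylsilyl) ether 9 (not isolated)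
Conditions: TMSOTf, 2,2'-bipyridyl, MeCN, 0 °C to rt; then H2O
Reagents that add atoms: none
Why: The silyl triflate with 2,2'-bipyridyl converts aryl methoxymethyl ethers into aryl silyl ethers without free protic acid and water then cleaves the O–Si bonds, which avoids the ipso-protodesilylation that Brønsted acid would cause at a silylated carbon activated by three oxygen substituents.

Step 6
Reactants: 10 5-methoxy-4-[(4-methoxyphenyl)ethynyl]-2-(trimethylsilyl)benzene-1,3-diol; 11 1-iodo-2,4-dimethoxybenzene
Product: 12 (2,4-dimethoxyphenyl)[6-hydroxy-4-methoxy-2-(4-methoxyphenyl)-7-(trimethylsilyl)-1-benzofuran-3-yl]methanone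
Conditions: Pd(PPh3)4 (5 mol%), KOAc, CO (1 atm), MeCN, 45 °C
Reagents that add atoms: carbon monoxide, [C-]#[O+]
Why: In this carbonylative annulation of an ortho-alkynylphenol, oxidative addition of 11 to zerovalent palladium and CO insertion give an aroylpalladium species that activates the alkyne for 5-endo-dig attack of the C3 hydroxyl (the only one ortho to the alkyne), reductive elimination forms the C3–acyl bond, and with the weak base KOAc the hindered C1 hydroxyl stays protonated and should not be aroylated.

Step 7
Reactants: 12 (2,4-dimethoxyphenyl)[6-hydroxy-4-methoxy-2-(4-methoxyphenyl)-7-(trimethylsilyl)-1-benzofuran-3-yl]methanone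
Product: 13 3-(2,4-dimethoxybenzoyl)-4-methoxy-2-(4-methoxyphenyl)-7-(trimethylsilyl)-1-benzofuran-6-yl trifluoromethanesulfonate
Conditions: NaH, THF, 0 °C; then PhNTf2, 0 °C to rt
Reagents that add atoms: N-phenylbis(trifluoromethanesulfonimide), O=S(=O)(N(c1ccccc1)S(=O)(=O)C(F)(F)F)C(F)(F)F
Why: Sulfonylation of the sodium phenoxide by PhNTf2 (phenol triflation) is fluoride-free, and it is placed after furan closure because a free hydroxyl on the other side of the silyl group would make the silyl triflate base-labile through a carbon-to-oxygen silyl shift.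

Step 8
Reactants: 13 3-(2,4-dimethoxybenzoyl)-4-methoxy-2-(4-methoxyphenyl)-7-(trimethylsilyl)-1-benzofuran-6-yl trifluoromethanesulfonate; 14 3-(4-methoxyphenyl)propanoic acid
Product: 16 1-[3-(2,4-dimethoxybenzoyl)-6-hydroxy-4-methoxy-2-(4-methoxyphenyl)-1-benzofuran-7-yl]-3-(4-methoxyphenyl)propan-1-one, via 6,7-benzofuranyne 15 (not isolated)
Conditions: CsF, THF, 125 °C, sealed tube
Reagents that add atoms: none
Why: Fluoride removes the C7 silyl group with loss of the C6 triflate to give aryne 15; the carboxylate of 14 then adds through oxygen at C6, and the C7 aryl anion attacks the carbonyl of the new aryl ester through a four-membered alkoxide that opens to the C7 ketone and the C6 phenoxide. The closest known reaction type is the insertion of fluoride-generated arynes into the acyl–oxygen bond of carboxylic acids to give ortho-hydroxyaryl ketones, with 3-alkoxybenzynes and 6,7-indolynes as models for the orientation. No ring is closed and no stereocenter is formed; the four-membered species is only a transient on the way to the acyl shift. The step needs oxygen at C6 and carbon at C7: O1 on C7a withdraws inductively and distorts the aryne, so the nucleophile should attack the distal carbon C6 and the charge should develop at C7 beside the electronegative atom. It also needs acyl transfer to outrun protonation of the C7 anion, which the hot aprotic medium, the excess of CsF (the acid is present only as its carboxylate) and the slow, solubility-limited release of the aryne should secure.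

Step 9
Reactants: 16 1-[3-(2,4-dimethoxybenzoyl)-6-hydroxy-4-methoxy-2-(4-methoxyphenyl)-1-benzofuran-7-yl]-3-(4-methoxyphenyl)propan-1-one
Product: 17 1-[3-(2,4-dihydroxybenzoyl)-4,6-dihydroxy-2-(4-hydroxyphenyl)-1-benzofuran-7-yl]-3-(4-hydroxyphenyl)propan-1-one
Conditions: BBr3, CH2Cl2, −78 °C to rt; then H2O
Reagents that add atoms: none
Why: BBr3 cleaves aryl methyl ethers by aryloxyborane formation and bromide attack on the methyl group (Lewis-acid demethylation); the two ethers ortho or peri to a ketone should go first through chelation, an excess should remove the other three, and the ketones and the benzofuran are inert.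

Compound list
1 | 5-methoxyresorcinol (5-methoxybenzene-1,3-diol) | COc1cc(O)cc(O)c1 | starting material
2 | 1-methoxy-3,5-bis(methoxymethoxy)benzene | COCOc1cc(OC)cc(OCOC)c1 | intermediate
3 | [4-methoxy-2,6-bis(methoxymethoxy)phenyl]lithium | COCOc1cc(OC)cc(OCOC)c1[Li] | intermediate
4 | [4-methoxy-2,6-bis(methoxymethoxy)phenyl]trimethylsilane | COCOc1cc(OC)cc(OCOC)c1[Si](C)(C)C | intermediate
5 | [6-methoxy-2,4-bis(methoxymethoxy)-3-(trimethylsilyl)phenyl]lithium | COc1cc(OCOC)c([Si](C)(C)C)c(OCOC)c1[Li] | intermediate
6 | [3-iodo-4-methoxy-2,6-bis(methoxymethoxy)phenyl]trimethylsilane | COc1cc(OCOC)c([Si](C)(C)C)c(OCOC)c1I | intermediate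
7 | 4-ethynylanisole (1-ethynyl-4-methoxybenzene) | C#Cc1ccc(OC)cc1 | starting material
8 | {4-methoxy-3-[(4-methoxyphenyl)ethynyl]-2,6-bis(methoxymethoxy)phenyl}trimethylsilane | COc1ccc(C#Cc2c(OC)cc(OCOC)c([Si](C)(C)C)c2OCOC)cc1 | intermediate
9 | {4-methoxy-3-[(4-methoxyphenyl)ethynyl]-2,6-bis(trimethylsilyloxy)phenyl}trimethylsilane | COc1ccc(C#Cc2c(OC)cc(O[Si](C)(C)C)c([Si](C)(C)C)c2O[Si](C)(C)C)cc1 | intermediate
10 | 5-methoxy-4-[(4-methoxyphenyl)ethynyl]-2-(trimethylsilyl)benzene-1,3-diol | COc1ccc(C#Cc2c(OC)cc(O)c([Si](C)(C)C)c2O)cc1 | intermediate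
11 | 1-iodo-2,4-dimethoxybenzene | COc1ccc(I)c(OC)c1 | starting material
12 | (2,4-dimethoxyphenyl)[6-hydroxy-4-methoxy-2-(4-methoxyphenyl)-7-(trimethylsilyl)-1-benzofuran-3-yl]methanone | COc1cc(O)c([Si](C)(C)C)c2oc(-c3ccc(OC)cc3)c(C(=O)c3ccc(OC)cc3OC)c12 | intermediate
13 | 3-(2,4-dimethoxybenzoyl)-4-methoxy-2-(4-methoxyphenyl)-7-(trimethylsilyl)-1-benzofuran-6-yl trifluoromethanesulfonate | COc1cc(OS(=O)(=O)C(F)(F)F)c([Si](C)(C)C)c2oc(-c3ccc(OC)cc3)c(C(=O)c3ccc(OC)cc3OC)c12 | intermediate
14 | 3-(4-methoxyphenyl)propanoic acid | COc1ccc(CCC(=O)O)cc1 | starting material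
15 | (2,4-dimethoxyphenyl)[4-methoxy-2-(4-methoxyphenyl)-6,7-didehydro-1-benzofuran-3-yl]methanone (6,7-benzofuranyne) | COC1=CC#CC2=C1C(C(=O)c1ccc(OC)cc1OC)=C(c1ccc(OC)cc1)O2 | intermediate
16 | 1-[3-(2,4-dimethoxybenzoyl)-6-hydroxy-4-methoxy-2-(4-methoxyphenyl)-1-benzofuran-7-yl]-3-(4-methoxyphenyl)propan-1-one | O=C(CCc1ccc(OC)cc1)c1c(O)cc(OC)c2c(C(=O)c3ccc(OC)cc3OC)c(-c3ccc(OC)cc3)oc12 | intermediate
17 | 1-[3-(2,4-dihydroxybenzoyl)-4,6-dihydroxy-2-(4-hydroxyphenyl)-1-benzofuran-7-yl]-3-(4-hydroxyphenyl)propan-1-one | O=C(CCc1ccc(O)cc1)c1c(O)cc(O)c2c(C(=O)c3ccc(O)cc3O)c(-c3ccc(O)cc3)oc12 | target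

Total step count: 9. Longest linear sequence: 9 steps (1 to 17); compounds 7, 11 and 14 enter as purchased.

Steps most likely to fail

Step 8. The C7 aryl anion may be protonated before it reaches the ester carbonyl, which would stop the sequence at the C6 aryl ester. The product phenoxide may also add to a second aryne, or the carboxylate may add with the reverse orientation. The fallback avoids the aryne, sets out from 12 and comes back to the route at 17. O-Methylation of 12 (MeI, K2CO3, acetone) should give (2,4-dimethoxyphenyl)[4,6-dimethoxy-2-(4-methoxyphenyl)-7-(trimethylsilyl)-1-benzofuran-3-yl]methanone F1. Ipso-iododesilylation with ICl (CH2Cl2, −78 °C) replaces silicon by iodine at C7 only and should give (2,4-dimethoxyphenyl)[7-iodo-4,6-dimethoxy-2-(4-methoxyphenyl)-1-benzofuran-3-yl]methanone F2. Hydroboration of 4-methoxystyrene with 9-BBN in THF gives 9-[2-(4-methoxyphenyl)ethyl]-9-borabicyclo[3.3.1]nonane F3. Carbonylative Suzuki–Miyaura coupling of F2 with F3 (Pd(PPh3)4, K3PO4, CO 1 atm, dioxane, 60 °C) should give 1-[3-(2,4-dimethoxybenzoyl)-4,6-dimethoxy-2-(4-methoxyphenyl)-1-benzofuran-7-yl]-3-(4-methoxyphenyl)propan-1-one F4. BBr3 under the conditions of step 9 then removes six methyl ethers and gives 17.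

Step 6. The aroylpalladium intermediate may acylate the free C1 hydroxyl instead of triggering ring closure, or the alkyne may cyclize without taking up CO and the aryl group. The fallback separates ring closure from acylation, sets out from 10 and comes back at 13. Base-mediated 5-endo-dig cyclization (Cs2CO3, DMF, 60 °C) should give 4-methoxy-2-(4-methoxyphenyl)-7-(trimethylsilyl)-1-benzofuran-6-ol F5. Triflation as in step 7 gives 4-methoxy-2-(4-methoxyphenyl)-7-(trimethylsilyl)-1-benzofuran-6-yl trifluoromethanesulfonate F6. Friedel–Crafts acylation at C3 with 2,4-dimethoxybenzoyl chloride and SnCl4 (CH2Cl2, −40 to 0 °C) should then give 13. The triflate lowers the electron density of the benzo ring and so shields the C7–Si bond from ipso attack, while C3 remains the most nucleophilic carbon.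

Step 4. Oxidative addition into the electron-rich C–I bond, which has substituents on both ortho positions, may be so slow that oxidative homocoupling of 7 consumes the alkyne. The fallback reverses the roles of the coupling partners, sets out from 4 and comes back at 8. Lithiation as in step 3 and a DMF quench should give 6-methoxy-2,4-bis(methoxymethoxy)-3-(trimethylsilyl)benzaldehyde F7. Ohira–Bestmann homologation (dimethyl (1-diazo-2-oxopropyl)phosphonate, K2CO3, MeOH, rt) gives [3-ethynyl-4-methoxy-2,6-bis(methoxymethoxy)phenyl]trimethylsilane F8. Sonogashira coupling of F8 with 4-iodoanisole (PdCl2(PPh3)2, CuI, Et3N, rt) gives 8, with the unhindered partner now as the halide.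

Further compounds
F1 | step 8 | (2,4-dimethoxyphenyl)[4,6-dimethoxy-2-(4-methoxyphenyl)-7-(trimethylsilyl)-1-benzofuran-3-yl]methanone | COc1cc(OC)c([Si](C)(C)C)c2oc(-c3ccc(OC)cc3)c(C(=O)c3ccc(OC)cc3OC)c12
F2 | step 8 | (2,4-dimethoxyphenyl)[7-iodo-4,6-dimethoxy-2-(4-methoxyphenyl)-1-benzofuran-3-yl]methanone | COc1cc(OC)c(I)c2oc(-c3ccc(OC)cc3)c(C(=O)c3ccc(OC)cc3OC)c12
F3 | step 8 | 9-[2-(4-methoxyphenyl)ethyl]-9-borabicyclo[3.3.1]nonane | COc1ccc(CCB2C3CCCC2CCC3)cc1
F4 | step 8 | 1-[3-(2,4-dimethoxybenzoyl)-4,6-dimethoxy-2-(4-methoxyphenyl)-1-benzofuran-7-yl]-3-(4-methoxyphenyl)propan-1-one | O=C(CCc1ccc(OC)cc1)c1c(OC)cc(OC)c2c(C(=O)c3ccc(OC)cc3OC)c(-c3ccc(OC)cc3)oc12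
F5 | step 6 | 4-methoxy-2-(4-methoxyphenyl)-7-(trimethylsilyl)-1-benzofuran-6-ol | COc1cc(O)c([Si](C)(C)C)c2oc(-c3ccc(OC)cc3)cc12
F6 | step 6 | 4-methoxy-2-(4-methoxyphenyl)-7-(trimethylsilyl)-1-benzofuran-6-yl trifluoromethanesulfonate | COc1cc(OS(=O)(=O)C(F)(F)F)c([Si](C)(C)C)c2oc(-c3ccc(OC)cc3)cc12
F7 | step 4 | 6-methoxy-2,4-bis(methoxymethoxy)-3-(trimethylsilyl)benzaldehyde | COc1cc(OCOC)c([Si](C)(C)C)c(OCOC)c1C=O
F8 | step 4 | [3-ethynyl-4-methoxy-2,6-bis(methoxymethoxy)phenyl]trimethylsilane | COc1cc(OCOC)c([Si](C)(C)C)c(OCOC)c1C#C
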